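Compound numbers refer to the steps and the compound list below. Atom labels follow the target: carbocycle C1 (methyl, homoprenyl), C2 (prenyl), C3, C4 (prenyl), C10 (ketone), C7 (prenyl), C8 (ketone), C9 (isobutyryl); lactone bridge C4–C5(=O)–O6–C7.

## Analysis of the target

Target 30 is an 8-oxabicyclo[5.2.1]decane-6,9,10-trione. An eight-membered carbocycle (C1–C2–C3–C4–C10–C7–C8–C9) is spanned from C4 to C7 by the lactone unit C5(=O)–O6, so that C4, C5, O6, C7 and C10 form a 3,3,5,5-tetrasubstituted furan-2,4-dione. There are five stereocentres: quaternary C1, C2 with its prenyl cis to the C1 methyl, the two quaternary bridgeheads C4 and C7, and C9. The bridgeheads fix each other through the bicycle, but their sense relative to C1/C2 must be set deliberately: the lactone bridge lies on the ring face that carries the C2 prenyl and the C1 methyl. C9 carries the isobutyryl group cis to the C1 methyl and sits between two ketones, so it is configurationally labile. The sensitive groups are four trisubstituted alkenes (protic and Lewis acids, electrophilic halogen, peracids), two non-enolisable 1,3-dicarbonyl arrays around C4 and C7 (retro-Claisen cleavage by hydroxide or alkoxide) and the acidic β-diketone at C9. The difficulties are the medium ring, the vicinal C1/C2 pair with a quaternary centre, and the correlation of the remote bridgeheads with C1/C2. The strategy rests on the five-carbon chain C3–C2–C1–C9–C8. If C3 and C8 are joined, it becomes a cyclopentanone with C3 as carbonyl carbon, C2 as α-carbon, C1 as β-carbon and C8 as α′-carbon. Conjugate addition and enolate trapping on a cyclopentenone can therefore set C1 and C2, and a later cut between C3 and C8 releases the chain with both ends differentiated.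

## Retrosynthetic reasoning

**C9–acyl bond (30 ⇒ 27 + 28).** The isobutyryl group is removed first. In 27 the C9 methylene is the only enolisable position, because C4 and C7 are quaternary, so an aldol addition to 28 followed by oxidation needs no regiocontrol. The labile C9 centre is formed last and left to equilibrate.

**C7–C8 bond (27 ⇒ 26 ⇒ 25).** The eight-membered ring is opened between C7 and C8. Forward, the enolate of the C10 ketone in 25 must add to the C8 aldehyde. This cut is chosen because C7 becomes quaternary in the ring closure itself: the five-atom tether hanging from C4 can only reach the enolate face on which it stands. The C7 configuration therefore follows from C4 and needs no separate control. C8 arrives at the aldehyde level and is oxidised afterwards.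

**Lactone ring (25 ⇒ 23 ⇒ 21 ⇒ 20).** The furandione is traced to an acyclic β-keto ester 20. Oxygenation of the only enolisable carbon (C7) gives 21, and lactonisation onto the C5 carboxyl gives 23. Building the lactone before the medium ring keeps this chemistry on an unstrained substrate.

**C4–prenyl bond (20 ⇒ 19 + 7).** The quaternary centre C4 is disconnected at its prenyl group. The forward alkylation must choose one face of an acyclic enolate, and the existing centres at C1/C2 are too remote to do so. The choice is therefore placed under catalyst control, and the more reactive electrophile is kept for the quaternisation.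

**C3–C4 bond (19 ⇒ 15 + 18; 18 ⇒ 16 + 7).** The two halves are joined by alkylating β-keto ester 18 with primary iodide 15. Fragment 18 already holds C5, C4, C10, C7 and the C7 prenyl group, and comes in one step from 16 and 7.

**Re-closing the template (15 ⇒ 14 ⇒ 13 ⇒ 12 ⇒ 11 ⇒ 10).** Iodide 15 is the differentiated form of diol 13, obtained by silylating the less hindered C8 hydroxyl and substituting at C3. Diol 13 comes from ester aldehyde 12, the product of cutting the C3–C8 bond of α′-hydroxy ketone 11. Ketone 10 is thus a scaffold whose only task is to hold C1 and C2 in a ring while they are set.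

**C1–methyl and C2–prenyl bonds (10 ⇒ 5 + 6 + 7).** Both bonds are cut in one operation: methyl from 6 is added to the β-carbon of enone 5 under chiral copper catalysis, and the enolate is trapped by 7. This is the step that carries the strategy.

**Enone (5 ⇒ 1 + 2).** Enone 5 comes from addition of the Grignard reagent of 1 to vinylogous ester 2 with acidic work-up.

## Alternatives that were turned down

**Alternative 1:** The C1–C9 bond is cut. A twelve-membered allylic β-keto lactone A2 would be doubly deprotonated with a lithium amide; its [3,3] Carroll rearrangement forms C1–C9, contracts the macrocycle to the eight-membered ring and, after decarboxylation, gives trione A1 with a vinyl group on C1 and a free C9 methylene.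
- For it: the medium ring arises by ring contraction through a six-membered cyclic transition state. On this point it is stronger than the chosen route, which pays the entropic cost of a direct eight-membered closure in step 15.
- Against it: A1 carries vinyl where the target needs homoprenyl, so three carbons must be added on a trione that tolerates neither base nor nucleophiles.
- Against it: the C1 configuration depends on the alkene geometry of A2 and on the chair or boat preference of a rearrangement inside a macrocycle, which is hard to predict.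
- Against it: A2 already needs the complete furandione with C4/C7 matched to C2, a stereodefined trisubstituted allylic alcohol and a macrolactonisation, and its dianion must form next to two cleavage-prone dicarbonyl arrays.
- Comparison: the chosen route sets C1 in its second step, by catalyst control on an achiral eleven-carbon enone, with the homoprenyl chain already in place.

**Alternative 2:** The C4–C10 bond and the O6–C5 bond are cut. An acyclic tertiary α-bromo ester A4 would be reduced by divalent samarium to a trivalent samarium enolate, which adds to the C10 aldehyde; desilylation in the same flask lactonises O6 onto C5 and gives hydroxy lactone A3.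
- For it: the enolate is generated regiospecifically without base, the chelated aldolate is well suited to medium rings, and both rings close in one flask. On step economy, and on avoiding a strong base next to an enolisable aldehyde, it is stronger than the chosen ring closure.
- Against it: A4 contains C7 as an acyclic quaternary carbinol flanked by a ketone and an aldehyde. It must be made as one enantiomer matched to C1/C2 with no ring to enforce it, and it is labile to retro-aldol cleavage.
- Against it: the α-silyloxy ketone at C8 and the aldehyde are themselves reducible by divalent samarium.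
- Against it: C4 arises from a planar enolate, and only the epimer with C5 cis to O6 can lactonise. A3 still needs oxidation at C10 and acylation at C9.
- Comparison: the chosen route creates C7 in the ring closure, where the tether dictates the face, and sets C4 earlier by a catalyst-controlled alkylation of a simple β-keto ester.

**Alternative 3:** The O6–C7 bond is cut. Cyclooctane-1,3-dione acid A6 would be oxidised at a graphite anode with catalytic iodide; the C7 enol is activated by hypoiodite and the C4 carboxylate closes the lactone to give A5.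
- For it: the carboxylate can only reach one face of C7, so the bridgehead relation is forced just as in the chosen route. A5 is the same compound as 27, so the final C9 acylation is shared. No stoichiometric oxidant is needed, and from A6 it is shorter than the hydroxylation, lactonisation, aldol and oxidation sequence used here; on that point it is stronger.
- Against it: it does not make the eight-membered ring. A6 still requires a medium-ring C–C closure, which is the real difficulty.
- Against it: A6 is a β-keto acid and prone to decarboxylation.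
- Against it: electrophilic monovalent iodine meets four trisubstituted alkenes, and the C4 carboxyl with the C4 prenyl group is a γ,δ-unsaturated acid, a classical iodolactonisation substrate.
- Comparison: the chosen route introduces O6 with an oxygen-transfer reagent that leaves alkenes untouched, and it provides a defined way to the ring.

Key step: step 2

Assumption: C9 lies between two carbonyl groups and is epimerisable, so its configuration in the target is taken to be the thermodynamically preferred one (isobutyryl trans to the homoprenyl group on C1) and is reached by equilibration.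

## Route

Step 1
Reactants: 1 5-bromo-2-methylpent-2-ene; 2 3-ethoxycyclopent-2-en-1-one
Product: 5 3-(4-methylpent-3-en-1-yl)cyclopent-2-en-1-one, via homoprenylmagnesium bromide 3 (not isolated), via ethoxy carbinol 4 (not isolated)
Conditions: Mg, THF, rt; 2, THF, 0 °C; 1 M HCl, 0 °C → rt
Reagents that add atoms: none
Why: Grignard 1,2-addition to the vinylogous ester followed by acid hydrolysis of the enol ether with loss of the tertiary hydroxyl (Stork–Danheiser transposition) gives the 3-substituted enone; no stereocentre is formed.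

Step 2
Reactants: 5 3-(4-methylpent-3-en-1-yl)cyclopent-2-en-1-one; 6 trimethylaluminium; 7 1-bromo-3-methylbut-2-ene
Product: 10 (2R,3S)-3-methyl-3-(4-methylpent-3-en-1-yl)-2-(3-methylbut-2-en-1-yl)cyclopentan-1-one, via aluminium enolate 8 (not isolated), via lithium aluminate enolate 9 (not isolated)
Conditions: Cu(OTf)2 (2 mol%), O,O′-(1,1′-binaphthalene-2,2′-diyl) N,N-bis(1-phenylethyl)phosphoramidite (4 mol%; axis and amine centres of unlike configuration; the enantiomer that gives (S)-8), 6, Et2O, −30 °C; MeLi, THF, −30 °C; 7, −30 → 0 °C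
Reagents that add atoms: none
Why: AlMe3 reduces Cu(OTf)2 to a monovalent copper–phosphoramidite complex and passes methyl to copper; this species binds the aluminium-activated enone as a π-complex, adds at C1 to a trivalent copper intermediate and reductively eliminates to give the C1–CH3 bond and aluminium enolate 8. The closest known reaction type is the copper/phosphoramidite-catalysed asymmetric conjugate addition of trialkylaluminium reagents to β-substituted cycloalkenones with alkylation of the resulting enolate. The step closes no ring; it forms two skeletal bonds, C1–CH3 and C2–CH2 of the prenyl group. Quaternary C1 (S in 10) is set by the chiral ligand, whose absolute configuration is chosen so that methyl is delivered to the required enone face. Because 8 is a poor nucleophile, MeLi converts it into aluminate 9, which is alkylated at carbon by 7 in an SN2 reaction at the primary allylic position. C2 (R in 10) is controlled by C1: the electrophile approaches the enolate face away from the larger homoprenyl chain, so prenyl ends up cis to the C1 methyl, which should also be the more stable arrangement if C2 equilibrates. The step needs alkylation at C2 and not at C8, which the conjugate addition secures by generating the C2=C3 enolate specifically, and it needs monoalkylation, which the reactive allylic bromide at low temperature favours over proton exchange.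

Step 3
Reactants: 10 (2R,3S)-3-methyl-3-(4-methylpent-3-en-1-yl)-2-(3-methylbut-2-en-1-yl)cyclopentan-1-one
Product: 11 (2R,3S)-5-hydroxy-3-methyl-3-(4-methylpent-3-en-1-yl)-2-(3-methylbut-2-en-1-yl)cyclopentan-1-one (C5 epimers)
Conditions: KN(SiMe3)2, THF, −78 °C; 2-(phenylsulfonyl)-3-phenyloxaziridine, −78 °C; AcOH
Reagents that add atoms: 2-(phenylsulfonyl)-3-phenyloxaziridine, O=S(=O)(c1ccccc1)N1OC1c1ccccc1
Why: Kinetic deprotonation takes the unhindered α′-methylene C8 and not the C2 methine next to the quaternary centre, and the N-sulfonyloxaziridine hydroxylates the enolate without touching the alkenes; the carbinol configuration is irrelevant because C8 becomes a carbonyl in step 4.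

Step 4
Reactants: 11 (2R,3S)-5-hydroxy-3-methyl-3-(4-methylpent-3-en-1-yl)-2-(3-methylbut-2-en-1-yl)cyclopentan-1-one
Product: 12 methyl (2R,3S)-3,7-dimethyl-2-(3-methylbut-2-en-1-yl)-3-(2-oxoethyl)oct-6-enoate
Conditions: Pb(OAc)4, MeOH–toluene 1:1, 0 °C
Reagents that add atoms: methanol, CO
Why: Glycol-type cleavage of the α-ketol through its methyl hemiketal by tetravalent lead cuts the C3–C8 bond and delivers C3 as methyl ester and C8 as aldehyde; isolated trisubstituted alkenes react much more slowly at 0 °C.

Step 5
Reactants: 12 methyl (2R,3S)-3,7-dimethyl-2-(3-methylbut-2-en-1-yl)-3-(2-oxoethyl)oct-6-enoate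
Product: 13 (2R,3S)-3-(2-hydroxyethyl)-3,7-dimethyl-2-(3-methylbut-2-en-1-yl)oct-6-en-1-ol
Conditions: LiAlH4, Et2O, 0 °C; aq. NaOH work-up
Reagents that add atoms: none
Why: Hydride reduction of ester and aldehyde is faster than enolisation at C2, and it removes at once the citronellal-like aldehyde, which under acid would undergo carbonyl-ene cyclisation onto the homoprenyl alkene.

Step 6
Reactants: 13 (2R,3S)-3-(2-hydroxyethyl)-3,7-dimethyl-2-(3-methylbut-2-en-1-yl)oct-6-en-1-ol
Product: 14 (2R,3S)-3-{2-[(tert-butyldiphenylsilyl)oxy]ethyl}-3,7-dimethyl-2-(3-methylbut-2-en-1-yl)oct-6-en-1-ol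
Conditions: t-BuPh2SiCl (1.05 equiv), imidazole, CH2Cl2, −20 °C
Reagents that add atoms: tert-butyl(chloro)diphenylsilane, CC(C)(C)[Si](Cl)(c1ccccc1)c1ccccc1
Why: Steric differentiation of two primary alcohols: the C8 hydroxyl sits on an unbranched CH2CH2 arm, whereas the C3 hydroxyl is β-branched and next to the quaternary centre, so the bulky silyl chloride should select C8.

Step 7
Reactants: 14 (2R,3S)-3-{2-[(tert-butyldiphenylsilyl)oxy]ethyl}-3,7-dimethyl-2-(3-methylbut-2-en-1-yl)oct-6-en-1-ol
Product: 15 tert-butyl{[(3S)-3-[(2R)-1-iodo-5-methylhex-4-en-2-yl]-3,7-dimethyloct-6-en-1-yl]oxy}diphenylsilane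
Conditions: I2, PPh3, imidazole, CH2Cl2, 0 °C → rt
Reagents that add atoms: iodine, II
Why: Appel-type iodination: iodide displaces the alkoxyphosphonium at primary C3 under buffered conditions that spare the silyl ether and the alkenes; C2 is not involved.

Step 8
Reactants: 16 tert-butyl 3-oxobutanoate; 7 1-bromo-3-methylbut-2-ene
Product: 18 tert-butyl 7-methyl-3-oxooct-6-enoate, via acetoacetate dianion 17 (not isolated)
Conditions: NaH, THF, 0 °C; n-BuLi, 0 °C; 7, 0 °C → rt; aq. NH4Cl
Reagents that add atoms: none
Why: Acetoacetate dianion alkylation: the more basic terminal carbanion reacts with the allylic bromide, giving the fragment that holds C5, C4, C10, C7 and the C7 prenyl group.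

Step 9
Reactants: 15 tert-butyl{[(3S)-3-[(2R)-1-iodo-5-methylhex-4-en-2-yl]-3,7-dimethyloct-6-en-1-yl]oxy}diphenylsilane; 18 tert-butyl 7-methyl-3-oxooct-6-enoate
Product: 19 tert-butyl (2RS)-2-[(2S,3S)-3-{2-[(tert-butyldiphenylsilyl)oxy]ethyl}-3,7-dimethyl-2-(3-methylbut-2-en-1-yl)oct-6-en-1-yl]-7-methyl-3-oxooct-6-enoate
Conditions: NaH, DMF, 0 °C; 15, 60 °C
Reagents that add atoms: none
Why: SN2 C-alkylation of the sodium enolate of the β-keto ester by the primary iodide forms C3–C4; the iodide is β-branched, hence the heating, and the unsubstituted enolate is used here so that the hindered electrophile meets the less hindered nucleophile; the C4 configuration is immaterial because C4 is re-enolised in step 10.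

Step 10
Reactants: 19 tert-butyl (2RS)-2-[(2S,3S)-3-{2-[(tert-butyldiphenylsilyl)oxy]ethyl}-3,7-dimethyl-2-(3-methylbut-2-en-1-yl)oct-6-en-1-yl]-7-methyl-3-oxooct-6-enoate; 7 1-bromo-3-methylbut-2-ene
Product: 20 tert-butyl (2R)-2-[(2S,3S)-3-{2-[(tert-butyldiphenylsilyl)oxy]ethyl}-3,7-dimethyl-2-(3-methylbut-2-en-1-yl)oct-6-en-1-yl]-7-methyl-2-(3-methylbut-2-en-1-yl)-3-oxooct-6-enoate
Conditions: 7 (1.5 equiv), CsOH·H2O, (S)-4,4-dibutyl-2,6-bis(3,4,5-trifluorophenyl)-4,5-dihydro-3H-dinaphtho[2,1-c:1′,2′-e]azepinium bromide (2 mol%; antipode if the sense of induction requires it), toluene, −40 → −20 °C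
Reagents that add atoms: none
Why: Asymmetric phase-transfer alkylation of an α-substituted β-keto tert-butyl ester: the chiral ammonium cation ion-pairs with the enolate and shields one face, so quaternary C4 (R) is set by the catalyst and not by the remote C1/C2 centres; the tert-butyl ester resists hydrolysis and the reactive allylic bromide makes the quaternisation feasible.

Step 11
Reactants: 20 tert-butyl (2R)-2-[(2S,3S)-3-{2-[(tert-butyldiphenylsilyl)oxy]ethyl}-3,7-dimethyl-2-(3-methylbut-2-en-1-yl)oct-6-en-1-yl]-7-methyl-2-(3-methylbut-2-en-1-yl)-3-oxooct-6-enoate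
Product: 21 tert-butyl (2R,4RS)-2-[(2S,3S)-3-{2-[(tert-butyldiphenylsilyl)oxy]ethyl}-3,7-dimethyl-2-(3-methylbut-2-en-1-yl)oct-6-en-1-yl]-4-hydroxy-7-methyl-2-(3-methylbut-2-en-1-yl)-3-oxooct-6-enoate
Conditions: KN(SiMe3)2, THF, −78 °C; 2-(phenylsulfonyl)-3-phenyloxaziridine, −78 °C; AcOH
Reagents that add atoms: 2-(phenylsulfonyl)-3-phenyloxaziridine, O=S(=O)(c1ccccc1)N1OC1c1ccccc1
Why: C4 is quaternary, so C7 is the only enolisable position of the ketone, and enolate hydroxylation installs O6 there; the C7 configuration does not matter because C7 is enolised again in step 15.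

Step 12
Reactants: 21 tert-butyl (2R,4RS)-2-[(2S,3S)-3-{2-[(tert-butyldiphenylsilyl)oxy]ethyl}-3,7-dimethyl-2-(3-methylbut-2-en-1-yl)oct-6-en-1-yl]-4-hydroxy-7-methyl-2-(3-methylbut-2-en-1-yl)-3-oxooct-6-enoate
Product: 23 (3R,5RS)-3-[(2S,3S)-3-{2-[(tert-butyldiphenylsilyl)oxy]ethyl}-3,7-dimethyl-2-(3-methylbut-2-en-1-yl)oct-6-en-1-yl]-3,5-bis(3-methylbut-2-en-1-yl)furan-2,4(3H,5H)-dione, via hydroxy acid 22 (not isolated)
Conditions: Me3SiOTf, 2,6-lutidine, CH2Cl2, 0 °C; aq. citric acid; EDC·HCl, DMAP (cat.), CH2Cl2, 0 °C → rt
Reagents that add atoms: none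
Why: The silyl triflate cleaves the tert-butyl ester by O-alkyl fission under buffered, non-protic conditions that spare the alkenes (protic acid would cyclise the C7 hydroxyl onto its own prenyl group), and carbodiimide-mediated γ-lactonisation (Steglich type), helped by the quaternary C4, should close the five-membered ring faster than the β-keto acid decarboxylates.

Step 13
Reactants: 23 (3R,5RS)-3-[(2S,3S)-3-{2-[(tert-butyldiphenylsilyl)oxy]ethyl}-3,7-dimethyl-2-(3-methylbut-2-en-1-yl)oct-6-en-1-yl]-3,5-bis(3-methylbut-2-en-1-yl)furan-2,4(3H,5H)-dione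
Product: 24 (3R,5RS)-3-[(2S,3S)-3-(2-hydroxyethyl)-3,7-dimethyl-2-(3-methylbut-2-en-1-yl)oct-6-en-1-yl]-3,5-bis(3-methylbut-2-en-1-yl)furan-2,4(3H,5H)-dione
Conditions: HF·pyridine, pyridine, THF, 0 °C → rt
Reagents that add atoms: none
Why: Fluoride cleavage of the silyl ether under buffered, weakly acidic conditions avoids the hydroxide or alkoxide that would open the β-keto lactone.

Step 14
Reactants: 24 (3R,5RS)-3-[(2S,3S)-3-(2-hydroxyethyl)-3,7-dimethyl-2-(3-methylbut-2-en-1-yl)oct-6-en-1-yl]-3,5-bis(3-methylbut-2-en-1-yl)furan-2,4(3H,5H)-dione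
Product: 25 (3R,5RS)-3-[(2S,3S)-3,7-dimethyl-2-(3-methylbut-2-en-1-yl)-3-(2-oxoethyl)oct-6-en-1-yl]-3,5-bis(3-methylbut-2-en-1-yl)furan-2,4(3H,5H)-dione
Conditions: Dess–Martin periodinane, NaHCO3, CH2Cl2, 0 °C → rt
Reagents that add atoms: none
Why: Buffered Dess–Martin oxidation gives the C8 aldehyde without acid, so the ene-prone aldehyde is generated under neutral conditions and used directly.

Step 15
Reactants: 25 (3R,5RS)-3-[(2S,3S)-3,7-dimethyl-2-(3-methylbut-2-en-1-yl)-3-(2-oxoethyl)oct-6-en-1-yl]-3,5-bis(3-methylbut-2-en-1-yl)furan-2,4(3H,5H)-dione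
Product: 26 (1R,3S,4S,7S)-6-hydroxy-4-methyl-1,3,7-tris(3-methylbut-2-en-1-yl)-4-(4-methylpent-3-en-1-yl)-8-oxabicyclo[5.2.1]decane-9,10-dione (C6 epimers)
Conditions: LiN(SiMe3)2 (1.05 equiv), THF, 2 mM, −78 → −40 °C; AcOH, −78 °C
Reagents that add atoms: none
Why: Intramolecular aldol addition, 8-(enolendo)-exo-trig: the lithium enolate of the C10 ketone, formed at C7 (the only α-proton of that ketone, acidified by the ring acyloxy oxygen), adds to the tethered C8 aldehyde under high dilution. The five-atom tether from C4 can only reach the enolate face on which it stands, so quaternary C7 forms with C8 cis to C3 and its configuration follows from C4; the C8 carbinol is uncontrolled and is removed in step 16, and the cold quench guards against retro-aldol and acyl migration.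

Step 16
Reactants: 26 (1R,3S,4S,7S)-6-hydroxy-4-methyl-1,3,7-tris(3-methylbut-2-en-1-yl)-4-(4-methylpent-3-en-1-yl)-8-oxabicyclo[5.2.1]decane-9,10-dione
Product: 27 (1R,3S,4S,7S)-4-methyl-1,3,7-tris(3-methylbut-2-en-1-yl)-4-(4-methylpent-3-en-1-yl)-8-oxabicyclo[5.2.1]decane-6,9,10-trione
Conditions: Dess–Martin periodinane, NaHCO3, CH2Cl2, rt
Reagents that add atoms: none
Why: Neutral oxidation of the secondary alcohol gives the C8 ketone without exposing the non-enolisable 1,3-dicarbonyl arrays to nucleophiles.

Step 17
Reactants: 27 (1R,3S,4S,7S)-4-methyl-1,3,7-tris(3-methylbut-2-en-1-yl)-4-(4-methylpent-3-en-1-yl)-8-oxabicyclo[5.2.1]decane-6,9,10-trione; 28 2-methylpropanal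
Product: 29 (1R,3S,4R,7S)-5-(1-hydroxy-2-methylpropyl)-4-methyl-1,3,7-tris(3-methylbut-2-en-1-yl)-4-(4-methylpent-3-en-1-yl)-8-oxabicyclo[5.2.1]decane-6,9,10-trione (epimers at C5 and at the carbinol carbon)
Conditions: LiN(SiMe3)2, THF, −78 °C; 28, −78 °C; AcOH
Reagents that add atoms: none
Why: C9 is the only enolisable position of 27 because C4 and C7 are quaternary, so the non-nucleophilic amide base gives one lithium enolate, which adds to the aldehyde in a directed aldol reaction; the new centres are not controlled and need not be.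

Step 18
Reactants: 29 (1R,3S,4R,7S)-5-(1-hydroxy-2-methylpropyl)-4-methyl-1,3,7-tris(3-methylbut-2-en-1-yl)-4-(4-methylpent-3-en-1-yl)-8-oxabicyclo[5.2.1]decane-6,9,10-trione
Product: 30 (1R,3S,4R,5R,7S)-4-methyl-1,3,7-tris(3-methylbut-2-en-1-yl)-4-(4-methylpent-3-en-1-yl)-5-(2-methylpropanoyl)-8-oxabicyclo[5.2.1]decane-6,9,10-trione (CNP0121153.1)
Conditions: Dess–Martin periodinane, CH2Cl2, rt; Et3N (cat.), CH2Cl2, rt
Reagents that add atoms: none
Why: Oxidation of the carbinol gives the β-diketone; C9, now between two carbonyl groups, equilibrates under the mild base to the configuration assumed to be preferred, with isobutyryl trans to the homoprenyl group on C1.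

## Compound list

1 | 5-bromo-2-methylpent-2-ene (homoprenyl bromide) | CC(C)=CCCBr | starting material
2 | 3-ethoxycyclopent-2-en-1-one | CCOC1=CC(=O)CC1 | starting material
3 | (4-methylpent-3-en-1-yl)magnesium bromide | CC(C)=CCC[Mg]Br | intermediate (not isolated)
4 | 3-ethoxy-1-(4-methylpent-3-en-1-yl)cyclopent-2-en-1-ol (racemic, present as its magnesium alkoxide) | CCOC1=CC(O)(CCC=C(C)C)CC1 | intermediate (not isolated)
5 | 3-(4-methylpent-3-en-1-yl)cyclopent-2-en-1-one | O=C1C=C(CCC=C(C)C)CC1 | intermediate
6 | trimethylaluminium | C[Al](C)C | starting material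
7 | 1-bromo-3-methylbut-2-ene (prenyl bromide) | CC(C)=CCBr | starting material
8 | dimethylaluminium (S)-3-methyl-3-(4-methylpent-3-en-1-yl)cyclopent-1-en-1-olate | CC(C)=CCC[C@]1(C)C=C(O[Al](C)C)CC1 | intermediate (not isolated)
9 | lithium trimethyl{[(S)-3-methyl-3-(4-methylpent-3-en-1-yl)cyclopent-1-en-1-yl]oxy}aluminate | CC(C)=CCC[C@]1(C)C=C(O[Al-](C)(C)C)CC1.[Li+] | intermediate (not isolated)
10 | (2R,3S)-3-methyl-3-(4-methylpent-3-en-1-yl)-2-(3-methylbut-2-en-1-yl)cyclopentan-1-one | CC(C)=CCC[C@]1(C)[C@@H](CC=C(C)C)C(=O)CC1 | intermediate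
11 | (2R,3S)-5-hydroxy-3-methyl-3-(4-methylpent-3-en-1-yl)-2-(3-methylbut-2-en-1-yl)cyclopentan-1-one (C5 epimers) | CC(C)=CCC[C@]1(C)[C@@H](CC=C(C)C)C(=O)C(O)C1 | intermediate
12 | methyl (2R,3S)-3,7-dimethyl-2-(3-methylbut-2-en-1-yl)-3-(2-oxoethyl)oct-6-enoate | CC(C)=CCC[C@](CC=O)(C)[C@@H](CC=C(C)C)C(=O)OC | intermediate
13 | (2R,3S)-3-(2-hydroxyethyl)-3,7-dimethyl-2-(3-methylbut-2-en-1-yl)oct-6-en-1-ol | CC(C)=CCC[C@](CCO)(C)[C@@H](CC=C(C)C)CO | intermediate
14 | (2R,3S)-3-{2-[(tert-butyldiphenylsilyl)oxy]ethyl}-3,7-dimethyl-2-(3-methylbut-2-en-1-yl)oct-6-en-1-ol | CC(C)=CCC[C@](CCO[Si](c1ccccc1)(c1ccccc1)C(C)(C)C)(C)[C@@H](CC=C(C)C)CO | intermediate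
15 | tert-butyl{[(3S)-3-[(2R)-1-iodo-5-methylhex-4-en-2-yl]-3,7-dimethyloct-6-en-1-yl]oxy}diphenylsilane | CC(C)=CCC[C@](CCO[Si](c1ccccc1)(c1ccccc1)C(C)(C)C)(C)[C@@H](CC=C(C)C)CI | intermediate
16 | tert-butyl 3-oxobutanoate (tert-butyl acetoacetate) | CC(=O)CC(=O)OC(C)(C)C | starting material
17 | lithium sodium dianion of tert-butyl 3-oxobutanoate | [Li+].[Na+].[CH2-]C(=O)[CH-]C(=O)OC(C)(C)C | intermediate (not isolated)
18 | tert-butyl 7-methyl-3-oxooct-6-enoate | CC(C)=CCCC(=O)CC(=O)OC(C)(C)C | intermediate
19 | tert-butyl (2RS)-2-[(2S,3S)-3-{2-[(tert-butyldiphenylsilyl)oxy]ethyl}-3,7-dimethyl-2-(3-methylbut-2-en-1-yl)oct-6-en-1-yl]-7-methyl-3-oxooct-6-enoate | CC(C)=CCC[C@](CCO[Si](c1ccccc1)(c1ccccc1)C(C)(C)C)(C)[C@@H](CC=C(C)C)CC(C(=O)OC(C)(C)C)C(=O)CCC=C(C)C | intermediate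
20 | tert-butyl (2R)-2-[(2S,3S)-3-{2-[(tert-butyldiphenylsilyl)oxy]ethyl}-3,7-dimethyl-2-(3-methylbut-2-en-1-yl)oct-6-en-1-yl]-7-methyl-2-(3-methylbut-2-en-1-yl)-3-oxooct-6-enoate | CC(C)=CCC[C@](CCO[Si](c1ccccc1)(c1ccccc1)C(C)(C)C)(C)[C@@H](CC=C(C)C)C[C@@](CC=C(C)C)(C(=O)OC(C)(C)C)C(=O)CCC=C(C)C | intermediate
21 | tert-butyl (2R,4RS)-2-[(2S,3S)-3-{2-[(tert-butyldiphenylsilyl)oxy]ethyl}-3,7-dimethyl-2-(3-methylbut-2-en-1-yl)oct-6-en-1-yl]-4-hydroxy-7-methyl-2-(3-methylbut-2-en-1-yl)-3-oxooct-6-enoate | CC(C)=CCC[C@](CCO[Si](c1ccccc1)(c1ccccc1)C(C)(C)C)(C)[C@@H](CC=C(C)C)C[C@@](CC=C(C)C)(C(=O)OC(C)(C)C)C(=O)C(O)CC=C(C)C | intermediate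
22 | (2R,4RS)-2-[(2S,3S)-3-{2-[(tert-butyldiphenylsilyl)oxy]ethyl}-3,7-dimethyl-2-(3-methylbut-2-en-1-yl)oct-6-en-1-yl]-4-hydroxy-7-methyl-2-(3-methylbut-2-en-1-yl)-3-oxooct-6-enoic acid | CC(C)=CCC[C@](CCO[Si](c1ccccc1)(c1ccccc1)C(C)(C)C)(C)[C@@H](CC=C(C)C)C[C@@](CC=C(C)C)(C(=O)O)C(=O)C(O)CC=C(C)C | intermediate (not isolated)
23 | (3R,5RS)-3-[(2S,3S)-3-{2-[(tert-butyldiphenylsilyl)oxy]ethyl}-3,7-dimethyl-2-(3-methylbut-2-en-1-yl)oct-6-en-1-yl]-3,5-bis(3-methylbut-2-en-1-yl)furan-2,4(3H,5H)-dione | CC(C)=CCC[C@](CCO[Si](c1ccccc1)(c1ccccc1)C(C)(C)C)(C)[C@@H](CC=C(C)C)C[C@@]2(CC=C(C)C)C(=O)OC(CC=C(C)C)C2=O | intermediate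
24 | (3R,5RS)-3-[(2S,3S)-3-(2-hydroxyethyl)-3,7-dimethyl-2-(3-methylbut-2-en-1-yl)oct-6-en-1-yl]-3,5-bis(3-methylbut-2-en-1-yl)furan-2,4(3H,5H)-dione | CC(C)=CCC[C@](CCO)(C)[C@@H](CC=C(C)C)C[C@@]2(CC=C(C)C)C(=O)OC(CC=C(C)C)C2=O | intermediate
25 | (3R,5RS)-3-[(2S,3S)-3,7-dimethyl-2-(3-methylbut-2-en-1-yl)-3-(2-oxoethyl)oct-6-en-1-yl]-3,5-bis(3-methylbut-2-en-1-yl)furan-2,4(3H,5H)-dione | CC(C)=CCC[C@](CC=O)(C)[C@@H](CC=C(C)C)C[C@@]2(CC=C(C)C)C(=O)OC(CC=C(C)C)C2=O | intermediate
26 | (1R,3S,4S,7S)-6-hydroxy-4-methyl-1,3,7-tris(3-methylbut-2-en-1-yl)-4-(4-methylpent-3-en-1-yl)-8-oxabicyclo[5.2.1]decane-9,10-dione (C6 epimers) | CC(C)=CCC[C@]1(C)[C@@H](CC=C(C)C)C[C@@]2(CC=C(C)C)C(=O)O[C@@](CC=C(C)C)(C(O)C1)C2=O | intermediate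
27 | (1R,3S,4S,7S)-4-methyl-1,3,7-tris(3-methylbut-2-en-1-yl)-4-(4-methylpent-3-en-1-yl)-8-oxabicyclo[5.2.1]decane-6,9,10-trione | CC(C)=CCC[C@]1(C)[C@@H](CC=C(C)C)C[C@@]2(CC=C(C)C)C(=O)O[C@@](CC=C(C)C)(C(=O)C1)C2=O | intermediate
28 | 2-methylpropanal (isobutyraldehyde) | CC(C)C=O | starting material
29 | (1R,3S,4R,7S)-5-(1-hydroxy-2-methylpropyl)-4-methyl-1,3,7-tris(3-methylbut-2-en-1-yl)-4-(4-methylpent-3-en-1-yl)-8-oxabicyclo[5.2.1]decane-6,9,10-trione (epimers at C5 and at the carbinol carbon) | CC(C)=CCC[C@]1(C)[C@@H](CC=C(C)C)C[C@@]2(CC=C(C)C)C(=O)O[C@@](CC=C(C)C)(C(=O)C1C(O)C(C)C)C2=O | intermediate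
30 | (1R,3S,4R,5R,7S)-4-methyl-1,3,7-tris(3-methylbut-2-en-1-yl)-4-(4-methylpent-3-en-1-yl)-5-(2-methylpropanoyl)-8-oxabicyclo[5.2.1]decane-6,9,10-trione (CNP0121153.1) | CC(C)=CCC[C@]1(C)[C@@H](CC=C(C)C)C[C@@]2(CC=C(C)C)C(=O)O[C@@](CC=C(C)C)(C(=O)[C@H]1C(=O)C(C)C)C2=O | target

## Step count and least certain steps

Total step count: 18. Longest linear sequence: 17 steps (steps 1–7 and 9–18); step 8 is a one-step branch that prepares fragment 18.

**Step 2 (key step).** The most likely failures are insufficient enantioface discrimination, because the five-membered enone is nearly flat and offers the catalyst little to grip, and incomplete C-alkylation of the aluminate, with protonation or proton exchange leading to alkylation at C8. Fallback: set out from Grignard reagent 3 and transfer the homoprenyl group instead of the methyl group. Copper-catalysed addition of 3 to 3-methylcyclopent-2-en-1-one F1 (Cu(OTf)2 with a chiral 4,5-diphenylimidazolinium carbene precursor), with Me3SiCl trapping, should give (S)-trimethyl{[3-methyl-3-(4-methylpent-3-en-1-yl)cyclopent-1-en-1-yl]oxy}silane F2. MeLi then releases the lithium enolate, which is alkylated with 7, and the route is rejoined at 10.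

**Step 15 (ring closure).** The base may deprotonate next to the aldehyde instead of at C7, which opens intermolecular aldol paths and attack of that enolate on the lactone carbonyl. The eight-membered closure may also be slow and reversible, and the new C8 alkoxide may take over the lactone acyl group from O6. Fallback: raise C8 to the acid level so that C7 carries the only acidic proton. From 25, chlorite oxidation (NaClO2, NaH2PO4, 2-methylbut-2-ene) gives the carboxylic acid F3, and carbodiimide coupling with N,O-dimethylhydroxylamine gives the N-methoxy-N-methylamide F4. LiN(SiMe3)2 under high dilution should then acylate the C7 enolate intramolecularly through a chelated tetrahedral intermediate and give 27 directly, so that steps 15 and 16 are replaced.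

**Step 10 (C4 quaternary centre).** Facial control may be poor, because the ion-paired catalyst has to distinguish the faces of an acyclic enolate that carries a bulky α-chain, and O-prenylation may compete. The wrong C4 epimer would carry through to the diastereomeric bicycle. Fallback: auxiliary control. From 19, condensation with valine tert-butyl ester (enantiomer matched to the required C4 configuration) gives the chiral enamino ester F5. Deprotonation with LiN(i-Pr)2 in toluene and alkylation with 7 through the chelated lithio-enamine gives the imine F6, and hydrolysis with aqueous citric acid returns to the route at 20.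

**Step 12 (lactonisation).** The free β-keto acid 22 may decarboxylate, or the α-ketol may transpose, before the ring closes. Fallback: a sequence that never passes through a free acid. From 20, the potassium enolate is iodinated (KN(SiMe3)2, then I2, −78 °C) to the α-iodo ketone F7. On warming with NaHCO3 in MeCN the ester carbonyl oxygen displaces iodide (5-exo-tet) and the tert-butyl group leaves as 2-methylpropene, the classical cyclisation of γ-halo acetoacetates to tetronic acids; the route is rejoined at 23.

**Step 9 (fragment union).** Substitution at the β-branched iodide may be slow, which gives time for elimination and O-alkylation. Fallback: reductive alkylation in place of substitution. From 14, Dess–Martin oxidation gives the aldehyde F8, Knoevenagel condensation with 18 (piperidinium acetate) gives the alkylidene keto ester F9, and conjugate reduction with diethyl 2,6-dimethyl-1,4-dihydropyridine-3,5-dicarboxylate returns to the route at 19. The integrity of C2, which is α to the aldehyde in F8, would have to be checked.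

## Further compounds

F1 | step 2 | 3-methylcyclopent-2-en-1-one | CC1=CC(=O)CC1
F2 | step 2 | (S)-trimethyl{[3-methyl-3-(4-methylpent-3-en-1-yl)cyclopent-1-en-1-yl]oxy}silane | CC(C)=CCC[C@]1(C)C=C(O[Si](C)(C)C)CC1
F3 | step 15 | {(1S)-1-methyl-1-(4-methylpent-3-en-1-yl)...}acetic acid: the carboxylic acid of 25 with C8 as CO2H | CC(C)=CCC[C@](CC(=O)O)(C)[C@@H](CC=C(C)C)C[C@@]2(CC=C(C)C)C(=O)OC(CC=C(C)C)C2=O
F4 | step 15 | N-methoxy-N-methylamide of F3 (C8 as C(=O)N(OMe)Me) | CC(C)=CCC[C@](CC(=O)N(C)OC)(C)[C@@H](CC=C(C)C)C[C@@]2(CC=C(C)C)C(=O)OC(CC=C(C)C)C2=O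
F5 | step 10 | enamino ester of 19 with valine tert-butyl ester (Z, nitrogen on C10; auxiliary drawn without its configuration here and in F6) | CC(C)=CCC[C@](CCO[Si](c1ccccc1)(c1ccccc1)C(C)(C)C)(C)[C@@H](CC=C(C)C)C/C(C(=O)OC(C)(C)C)=C(/NC(C(C)C)C(=O)OC(C)(C)C)CCC=C(C)C
F6 | step 10 | C4-prenylated imine of 20 with valine tert-butyl ester | CC(C)=CCC[C@](CCO[Si](c1ccccc1)(c1ccccc1)C(C)(C)C)(C)[C@@H](CC=C(C)C)C[C@@](CC=C(C)C)(C(=O)OC(C)(C)C)C(=NC(C(C)C)C(=O)OC(C)(C)C)CCC=C(C)C
F7 | step 12 | α-iodo ketone of 20 (iodine on C7, both epimers) | CC(C)=CCC[C@](CCO[Si](c1ccccc1)(c1ccccc1)C(C)(C)C)(C)[C@@H](CC=C(C)C)C[C@@](CC=C(C)C)(C(=O)OC(C)(C)C)C(=O)C(I)CC=C(C)C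
F8 | step 9 | (2R,3S)-3-{2-[(tert-butyldiphenylsilyl)oxy]ethyl}-3,7-dimethyl-2-(3-methylbut-2-en-1-yl)oct-6-enal | CC(C)=CCC[C@](CCO[Si](c1ccccc1)(c1ccccc1)C(C)(C)C)(C)[C@@H](CC=C(C)C)C=O
F9 | step 9 | alkylidene keto ester from F8 and 18 (C3=C4 alkene, E/Z mixture) | CC(C)=CCC[C@](CCO[Si](c1ccccc1)(c1ccccc1)C(C)(C)C)(C)[C@@H](CC=C(C)C)C=C(C(=O)OC(C)(C)C)C(=O)CCC=C(C)C
A1 | alternative 1 | 4-ethenyl-4-methyl-1,3,7-tris(3-methylbut-2-en-1-yl)-8-oxabicyclo[5.2.1]decane-6,9,10-trione (vinyl on C1, C9 unsubstituted) | C=C[C@]1(C)[C@@H](CC=C(C)C)C[C@@]2(CC=C(C)C)C(=O)O[C@@](CC=C(C)C)(C(=O)C1)C2=O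
A2 | alternative 1 | twelve-membered allylic β-keto lactone bridged by the furandione (E alkene drawn) | O=C1OC/C=C(\C)[C@@H](CC=C(C)C)C[C@@]2(CC=C(C)C)C(=O)O[C@@](CC=C(C)C)(C(=O)C1)C2=O
A3 | alternative 2 | bicyclic hydroxy lactone with C10 as carbinol | CC(C)=CCC[C@]1(C)[C@@H](CC=C(C)C)C[C@@]2(CC=C(C)C)C(=O)O[C@@](CC=C(C)C)(C(=O)C1)[C@H]2O
A4 | alternative 2 | acyclic methyl α-bromo ester with C10 aldehyde, C8 ketone and C7 triethylsilyl ether | CC(C)=CCC[C@@](C)(CC(=O)[C@](CC=C(C)C)(O[Si](CC)(CC)CC)C=O)[C@@H](CC=C(C)C)CC(Br)(CC=C(C)C)C(=O)OC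
A5 | alternative 3 | bicyclic furandione lacking the isobutyryl group (identical with 27) | CC(C)=CCC[C@]1(C)[C@@H](CC=C(C)C)C[C@@]2(CC=C(C)C)C(=O)O[C@@](CC=C(C)C)(C(=O)C1)C2=O
A6 | alternative 3 | cyclooctane-1,3-dione carrying the C4 carboxylic acid | CC(C)=CCC[C@]1(C)[C@@H](CC=C(C)C)C[C@@](CC=C(C)C)(C(=O)O)C(=O)C(CC=C(C)C)C(=O)C1
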